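**Retrosynthetic overview**

1. The 3(2H)-furanone (O, C10, C1, C2, C3) is a cyclodehydrated α-acyloxy methyl ketone: C3 is an acyl carbon held by the ring oxygen on C10, the carbon next to the C1 carbonyl. Opening C2=C3 therefore leads back to a nine-membered lactone (O, C3–C10) with an acetyl group on C10; closing it builds the furanone and the ten-membered carbocycle together, as a ring expansion.
2. The nine-membered (Z)-enoate lactone comes from RCM at C4=C5 of a methacrylate of the tertiary ketol; the α-methylene butyrolactone from MnO2 lactonisation of a 2-methylene-1,4-diol.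
3. The C6–C7–C8 triad comes from a boron syn-aldol (C7–C8) and an Evans–Tishchenko 1,3-anti reduction (C6); C10 from (S)-lactic acid through Seebach's dioxolanone; the epoxy ester from Sharpless epoxidation of angelyl alcohol.
4. Ring order: butyrolactone, then nine-membered lactone, then furanone and ten-membered carbocycle in the last step.

Key step: step 16

Remark on numbering: atoms are named by germacrane numbering of the target (C1 ketone, C2=C3 furanone alkene, C4=C5 ring alkene with C15 methyl, C6 ester carbinol, C7/C8 lactone fusion, C9 methylene, C10 quaternary carbon with C14 methyl, C11–C13 methylene lactone).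

Assumption: the Z enol borinate made with (+)-Ipc2BOTf is taken to attack the Re face of the aldehyde, and L-(+)-diethyl tartrate is taken to give the (2S)-epoxy alcohol as with other allylic alcohols; if either sense proves opposite, the antipodal reagent is used.

**Route**

Step 1
Reactants: 1 (2S,5S)-2-tert-butyl-5-methyl-1,3-dioxolan-4-one
Product: 3 (2S,5R)-2-tert-butyl-5-methyl-5-(prop-2-en-1-yl)-1,3-dioxolan-4-one, via lithium enolate 2 (not isolated)
Conditions: LiN(iPr)2, THF, −78 °C; allyl bromide, −78 → −30 °C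
Reagents that add atoms: allyl bromide, C=CCBr
Why: Seebach self-regeneration of stereocentres (enolate alkylation): the planar enolate is allylated on the face opposite the tert-butyl group, so the lactic acid centre is rebuilt with retention and C10 is set R.

Step 2
Reactants: 3 (2S,5R)-2-tert-butyl-5-methyl-5-(prop-2-en-1-yl)-1,3-dioxolan-4-one
Product: 5 (3R)-3-hydroxy-3-methylhex-5-en-2-one, via lithium hemiketal alkoxide 4 (not isolated)
Conditions: MeLi (1.1 equiv), Et2O, −78 °C; aq. NH4Cl
Reagents that add atoms: methyllithium, [Li]C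
Why: Single organolithium addition to a 1,3-dioxolan-4-one: the tetrahedral adduct should survive at −78 °C and collapse only on work-up, with loss of pivalaldehyde, to the tertiary α-ketol without touching the quaternary centre.

Step 3
Reactants: 5 (3R)-3-hydroxy-3-methylhex-5-en-2-one
Product: 6 (3R)-3-methyl-3-(trimethylsilyloxy)hex-5-en-2-one
Conditions: Me3SiCl, imidazole, DMF, 23 °C
Reagents that add atoms: chlorotrimethylsilane, C[Si](C)(C)Cl
Why: Silylation under non-enolising conditions protects the tertiary alcohol so that the β-oxygenated aldehyde of the next step cannot undergo retro-aldol cleavage.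

Step 4
Reactants: 6 (3R)-3-methyl-3-(trimethylsilyloxy)hex-5-en-2-one
Product: 8 (3R)-3-methyl-4-oxo-3-(trimethylsilyloxy)pentanal, via ozonide 7 (not isolated)
Conditions: O3, CH2Cl2, −78 °C; PPh3, −78 → 23 °C
Reagents that add atoms: ozone, [O-][O+]=O
Why: Ozonolysis with reductive work-up cleaves the only C=C bond to the C8 aldehyde; the aldehyde is used without storage.

Step 5
Reactants: 9 2-[(trimethylsilyl)methyl]prop-2-en-1-yl acetate; 10 (2E)-but-2-enoyl chloride
Product: 11 (5E)-2-methylidene-4-oxohept-5-en-1-yl acetate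
Conditions: TiCl4 (1.0 equiv), CH2Cl2, −78 °C
Reagents that add atoms: none
Why: Lewis acid acylation of an allylsilane (SE2′, Sakurai type) bonds the acyl carbon to the terminus remote from silicon and regenerates the 1,1-disubstituted alkene; at −78 °C the β,γ-enone should not move into conjugation.

Step 6
Reactants: 11 (5E)-2-methylidene-4-oxohept-5-en-1-yl acetate; 8 (3R)-3-methyl-4-oxo-3-(trimethylsilyloxy)pentanal
Product: 14 2-[(3R,5S,6R,8E)-5-hydroxy-3-methyl-2,7-dioxo-3-(trimethylsilyloxy)dec-8-en-6-yl]prop-2-en-1-yl acetate, via enol borinate 12 (not isolated), via boron aldolate 13 (not isolated)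
Conditions: (+)-Ipc2BOTf, iPr2NEt, CH2Cl2, −78 °C; then 8, −78 → −20 °C; H2O2, MeOH, pH 7 buffer, 0 °C
Reagents that add atoms: none
Why: Paterson boron aldol: soft enolisation at the doubly activated C7 methylene gives the Z enol borinate, the chair Zimmerman–Traxler transition state gives the 7,8-syn adduct, and the isopinocampheyl ligands direct attack to the Re face of the aldehyde, setting C7 and C8.

Step 7
Reactants: 14 the syn-aldol adduct
Product: 15 (3R,5S,6S,7S,8E)-6-[3-(acetyloxy)prop-1-en-2-yl]-7-hydroxy-3-methyl-2-oxo-3-(trimethylsilyloxy)dec-8-en-5-yl acetate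
Conditions: SmI2 (0.3 equiv), MeCHO (6 equiv), THF, −10 °C
Reagents that add atoms: acetaldehyde, CC=O
Why: Evans–Tishchenko reduction: the hemiacetal of the C8 hydroxyl with acetaldehyde delivers hydride to the C6 ketone inside a samarium-bridged chair, which sets C6 1,3-anti to C8 and leaves O8 acetylated and O6 free; the methyl ketone has no β-hydroxyl and is not reduced.

Step 8
Reactants: 16 methyl (2Z)-2-methylbut-2-enoate (methyl angelate)
Product: 17 (2Z)-2-methylbut-2-en-1-ol
Conditions: iBu2AlH (2.2 equiv), CH2Cl2, −78 °C; aq. potassium sodium tartrate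
Reagents that add atoms: none
Why: Hydride reduction of the ester to the allylic alcohol at low temperature keeps the Z geometry.

Step 9
Reactants: 17 (2Z)-2-methylbut-2-en-1-ol
Product: 18 [(2S,3R)-2,3-dimethyloxiran-2-yl]methanol
Conditions: Ti(OiPr)4 (10 mol%), L-(+)-diethyl tartrate (12 mol%), tBuOOH, 4 Å molecular sieves, CH2Cl2, −20 °C
Reagents that add atoms: tert-butyl hydroperoxide, CC(C)(C)OO
Why: Sharpless asymmetric epoxidation: the tartrate–titanium catalyst delivers oxygen to one face of the allylic alcohol, setting both epoxide centres (Z alkene gives the cis relation of CH2OH and the C3 methyl).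

Step 10
Reactants: 18 [(2S,3R)-2,3-dimethyloxiran-2-yl]methanol
Product: 19 (2R,3R)-2,3-dimethyloxirane-2-carboxylic acid
Conditions: RuCl3 (2 mol%), NaIO4 (3 equiv), CCl4/MeCN/H2O, 0 → 23 °C
Reagents that add atoms: water, O
Why: Catalytic ruthenium tetroxide oxidation takes the primary alcohol to the acid through the aldehyde hydrate and leaves the epoxide intact (the change from 2S to 2R is only a change of CIP priority).

Step 11
Reactants: 15 the 8-monoacetate; 19 (2R,3R)-2,3-dimethyloxirane-2-carboxylic acid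
Product: 21 (3R,5S,6R,7S,8E)-5-(acetyloxy)-6-[3-(acetyloxy)prop-1-en-2-yl]-3-methyl-2-oxo-3-(trimethylsilyloxy)dec-8-en-7-yl (2R,3R)-2,3-dimethyloxirane-2-carboxylate, via mixed anhydride 20 (not isolated)
Conditions: 19, 2,4,6-trichlorobenzoyl chloride, Et3N, toluene, 23 °C; then 15, DMAP, 23 → 40 °C
Reagents that add atoms: none
Why: Yamaguchi esterification acylates the hindered allylic C6 hydroxyl; the acid has no α-hydrogen, so it cannot epimerise.

Step 12
Reactants: 21 the epoxy ester diacetate
Product: 22 (3R,5S,6R,7S,8E)-3,5-dihydroxy-6-(3-hydroxyprop-1-en-2-yl)-3-methyl-2-oxodec-8-en-7-yl (2R,3R)-2,3-dimethyloxirane-2-carboxylate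
Conditions: K2CO3 (0.5 equiv), MeOH, 0 °C
Reagents that add atoms: none
Why: Mild methanolysis should remove the two acetates and the tertiary trimethylsilyl ether, while the α-quaternary (pivalate-like) epoxy ester is much slower to exchange or migrate.

Step 13
Reactants: 22 the triol
Product: 24 (1S,2E)-1-[(2S,3R)-2-[(2R)-2-hydroxy-2-methyl-3-oxobutyl]-4-methylidene-5-oxooxolan-3-yl]but-2-en-1-yl (2R,3R)-2,3-dimethyloxirane-2-carboxylate, via lactol 23 (not isolated)
Conditions: MnO2 (activated, 30 equiv), CH2Cl2, 23 °C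
Reagents that add atoms: none
Why: MnO2 oxidative lactonisation of a 2-methylene-1,4-diol: the primary allylic alcohol goes to the enal, the C8 hydroxyl closes the lactol and this is oxidised to the α-methylene-γ-butyrolactone, trans at C7/C8 as fixed by the aldol; the tertiary alcohol and the acylated C6 oxygen do not react.

Step 14
Reactants: 24 the hydroxy lactone
Product: 25 (2R)-1-[(2S,3R)-3-[(1S,2E)-1-{[(2R,3R)-2,3-dimethyloxirane-2-carbonyl]oxy}but-2-en-1-yl]-4-methylidene-5-oxooxolan-2-yl]-2-methyl-3-oxobutan-2-yl 2-methylprop-2-enoate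
Conditions: methacryloyl chloride, Et3N, DMAP (0.2 equiv), CH2Cl2, 0 → 23 °C
Reagents that add atoms: methacryloyl chloride, CC(=C)C(Cl)=O
Why: DMAP-catalysed acylation of the tertiary α-ketol, the only free hydroxyl, installs the C3–C4–C15 unit as the ester that later becomes the ring oxygen bridge.

Step 15
Reactants: 25 the methacrylate
Product: 26 nine-membered lactone: ester between the C10 oxygen and the C3 carboxyl of the (4Z)-2-methyl-enoate, 10-acetyl, 8,12-olide with 11(13)-methylene, 6-O-(2R,3R)-epoxyangelate, (6S,7R,8S,10R)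
Conditions: second-generation Hoveyda–Grubbs catalyst RuCl2(H2IMes)(=CH-C6H4-2-OiPr) (15 mol%), 1,4-benzoquinone, toluene (1 mM), 90 °C
Reagents that add atoms: none
Why: Ring-closing metathesis: the catalyst loads on the propenyl group and closes on the methacrylate with loss of propene; the nine-membered ring allows only the Z trisubstituted alkene, and the electron-poor 1,1-disubstituted methylene of the butyrolactone cannot form a viable ring.

Step 16
Reactants: 26 the nine-membered lactone
Product: 29 CNP0258430.3, 3,10-epoxy-1-oxogermacra-2,4(Z),11(13)-trien-12,8-olide 6-[(2R,3R)-2,3-dimethyloxirane-2-carboxylate], (6S,7R,8S,10R), via lithium enolate 27 (not isolated), via bridged hemiketal 28 (not isolated)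
Conditions: LiN(SiMe3)2 (1.2 equiv), THF (2 mM), −78 → −40 °C; AcOH; then TsOH·H2O (0.1 equiv), CH2Cl2, 23 °C
Reagents that add atoms: none
Why: Proposed new method: LiN(SiMe3)2 removes a proton from the only kinetically acidic site, the acetyl methyl group C2 (the butyrolactone and the epoxy ester have no α-hydrogen), and enolate 27 adds to the lactone carbonyl C3 held on the oxygen of the same carbon C10, giving hemiketal 28 (or its ring-opened 1,3-diketone tautomer), which loses water under acid to the vinylogous ester. The closest known reaction type is the base-induced Claisen-type cyclisation and dehydration of open-chain α-acyloxy ketones to 3(2H)-furanones (an aliphatic Baker–Venkataraman acyl transfer); new here is that the ester is a medium-ring lactone, so the acyl transfer is a ring expansion. The furanone closes in a 5-(enolexo)-exo-trig mode, and the same C2–C3 bond closes the ten-membered carbocycle C1–C10, the former lactone ring remaining as the nine-membered oxygen bridge. No new stereocentre remains (the hemiketal carbon becomes sp2), and C6, C7, C8, C10 and the 4,5-Z alkene are not touched. The step needs C-acylation to outrun conjugate addition to the α-methylene lactone; the five-membered transition state, the cisoid and therefore more electrophilic ester geometry of the nine-membered ring, high dilution and low temperature should secure this.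

**Compound list**

1 | (2S,5S)-2-tert-butyl-5-methyl-1,3-dioxolan-4-one | C[C@@H]1O[C@H](C(C)(C)C)OC1=O | starting material
2 | lithium enolate of 1 | CC1=C([O-])O[C@@H](C(C)(C)C)O1.[Li+] | intermediate
3 | (2S,5R)-2-tert-butyl-5-methyl-5-(prop-2-en-1-yl)-1,3-dioxolan-4-one | C=CC[C@@]1(C)O[C@H](C(C)(C)C)OC1=O | intermediate
4 | lithium hemiketal alkoxide, methyl adduct of 3 | C=CC[C@@]1(C)O[C@H](C(C)(C)C)OC1(C)[O-].[Li+] | intermediate
5 | (3R)-3-hydroxy-3-methylhex-5-en-2-one | C=CC[C@@](C)(O)C(C)=O | intermediate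
6 | (3R)-3-methyl-3-(trimethylsilyloxy)hex-5-en-2-one | C=CC[C@@](C)(O[Si](C)(C)C)C(C)=O | intermediate
7 | ozonide (1,2,4-trioxolane) of 6 | C1OC(C[C@@](C)(O[Si](C)(C)C)C(C)=O)OO1 | intermediate
8 | (3R)-3-methyl-4-oxo-3-(trimethylsilyloxy)pentanal | O=CC[C@@](C)(O[Si](C)(C)C)C(C)=O | intermediate
9 | 2-[(trimethylsilyl)methyl]prop-2-en-1-yl acetate | CC(=O)OCC(=C)C[Si](C)(C)C | starting material
10 | (2E)-but-2-enoyl chloride | C/C=C/C(Cl)=O | starting material
11 | (5E)-2-methylidene-4-oxohept-5-en-1-yl acetate | C/C=C/C(=O)CC(=C)COC(C)=O | intermediate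
12 | Z enol diisopinocampheylborinate of 11 | C/C=C/C(OB([C@H]1C[C@H]2C[C@H](C2(C)C)[C@@H]1C)[C@H]1C[C@H]2C[C@H](C2(C)C)[C@@H]1C)=C/C(=C)COC(C)=O | intermediate
13 | diisopinocampheylboron aldolate of 14 | C/C=C/C(=O)[C@H](C(=C)COC(C)=O)[C@@H](OB([C@H]1C[C@H]2C[C@H](C2(C)C)[C@@H]1C)[C@H]1C[C@H]2C[C@H](C2(C)C)[C@@H]1C)C[C@@](C)(O[Si](C)(C)C)C(C)=O | intermediate
14 | 2-[(3R,5S,6R,8E)-5-hydroxy-3-methyl-2,7-dioxo-3-(trimethylsilyloxy)dec-8-en-6-yl]prop-2-en-1-yl acetate | C/C=C/C(=O)[C@H](C(=C)COC(C)=O)[C@@H](O)C[C@@](C)(O[Si](C)(C)C)C(C)=O | intermediate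
15 | (3R,5S,6S,7S,8E)-6-[3-(acetyloxy)prop-1-en-2-yl]-7-hydroxy-3-methyl-2-oxo-3-(trimethylsilyloxy)dec-8-en-5-yl acetate | C/C=C/[C@H](O)[C@H](C(=C)COC(C)=O)[C@@H](OC(C)=O)C[C@@](C)(O[Si](C)(C)C)C(C)=O | intermediate
16 | methyl (2Z)-2-methylbut-2-enoate | C/C=C(/C)C(=O)OC | starting material
17 | (2Z)-2-methylbut-2-en-1-ol | C/C=C(/C)CO | intermediate
18 | [(2S,3R)-2,3-dimethyloxiran-2-yl]methanol | OC[C@]1(C)O[C@@H]1C | intermediate
19 | (2R,3R)-2,3-dimethyloxirane-2-carboxylic acid | OC(=O)[C@]1(C)O[C@@H]1C | intermediate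
20 | mixed anhydride of 19 and 2,4,6-trichlorobenzoic acid | O=C(OC(=O)c1c(Cl)cc(Cl)cc1Cl)[C@]2(C)O[C@@H]2C | intermediate
21 | (3R,5S,6R,7S,8E)-5-(acetyloxy)-6-[3-(acetyloxy)prop-1-en-2-yl]-3-methyl-2-oxo-3-(trimethylsilyloxy)dec-8-en-7-yl (2R,3R)-2,3-dimethyloxirane-2-carboxylate | C/C=C/[C@H](OC(=O)[C@]1(C)O[C@@H]1C)[C@H](C(=C)COC(C)=O)[C@@H](OC(C)=O)C[C@@](C)(O[Si](C)(C)C)C(C)=O | intermediate
22 | (3R,5S,6R,7S,8E)-3,5-dihydroxy-6-(3-hydroxyprop-1-en-2-yl)-3-methyl-2-oxodec-8-en-7-yl (2R,3R)-2,3-dimethyloxirane-2-carboxylate | C/C=C/[C@H](OC(=O)[C@]1(C)O[C@@H]1C)[C@H](C(=C)CO)[C@@H](O)C[C@@](C)(O)C(C)=O | intermediate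
23 | lactol of the C12 enal with the C8 hydroxyl (ring tautomer of the hydroxy enal) | C/C=C/[C@H](OC(=O)[C@]1(C)O[C@@H]1C)[C@@H]2C(=C)C(O)O[C@H]2C[C@@](C)(O)C(C)=O | intermediate
24 | (1S,2E)-1-[(2S,3R)-2-[(2R)-2-hydroxy-2-methyl-3-oxobutyl]-4-methylidene-5-oxooxolan-3-yl]but-2-en-1-yl (2R,3R)-2,3-dimethyloxirane-2-carboxylate | C/C=C/[C@H](OC(=O)[C@]1(C)O[C@@H]1C)[C@@H]2C(=C)C(=O)O[C@H]2C[C@@](C)(O)C(C)=O | intermediate
25 | methacrylate of 24 at the tertiary hydroxyl | C/C=C/[C@H](OC(=O)[C@]1(C)O[C@@H]1C)[C@@H]2C(=C)C(=O)O[C@H]2C[C@@](C)(OC(=O)C(C)=C)C(C)=O | intermediate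
26 | nine-membered (4Z)-enoate lactone (C3 carboxyl on the C10 oxygen), 10-acetyl, 11(13)-methylene-8,12-olide, 6-O-epoxyangelate, (6S,7R,8S,10R) | C=C1C(=O)O[C@H]2C[C@](C)(C(C)=O)OC(=O)/C(C)=C\[C@H](OC(=O)[C@]3(C)O[C@@H]3C)[C@H]12 | intermediate
27 | lithium enolate of 26 at the acetyl group | C=C1C(=O)O[C@H]2C[C@](C)(C(=C)[O-])OC(=O)/C(C)=C\[C@H](OC(=O)[C@]3(C)O[C@@H]3C)[C@H]12.[Li+] | intermediate
28 | bridged hemiketal (3-hydroxy-2,3-dihydro form of 29) | C=C1C(=O)O[C@H]2C[C@@]3(C)OC(O)(CC3=O)/C(C)=C\[C@H](OC(=O)[C@]4(C)O[C@@H]4C)[C@H]12 | intermediate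
29 | CNP0258430.3 | C=C1C(=O)O[C@H]2C[C@@]3(C)OC(=CC3=O)/C(C)=C\[C@H](OC(=O)[C@]3(C)O[C@@H]3C)[C@H]12 | target

**Step count and risks**

Total step count: 16 (four to aldehyde 8, one to ketone 11, three to acid 19, eight from the aldol onward).
Longest linear sequence: 12 steps (steps 1–4, 6, 7, 11–16, from 1 to 29).

Steps most likely to fail:

1. Step 16 (proposed new method). The bridged tetrahedral adduct may not form or may revert because of transannular strain in the medium ring, leaving the enolate to add to the methylene lactone. The fallback sets out from 25 and returns at 29. The same LiN(SiMe3)2 acylation and acid dehydration is run on the open-chain methacrylate 25, the known substrate class for this furanone synthesis, and should give the open-chain 5-isopropenyl-3(2H)-furanone F1. Ring-closing metathesis of F1 with the second-generation Hoveyda–Grubbs catalyst in hot dilute toluene then closes C4=C5, a ring closure known for furanone-bridged germacranolides, and gives 29 directly.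

2. Step 15. Ring closure may lose to oligomerisation because the methacrylate ester prefers the transoid conformer and the trisubstituted enoate forms slowly. The fallback sets out from 24 and returns at 26. The tertiary hydroxyl of 24 is esterified with 2-(diethoxyphosphoryl)propanoic acid (DCC, DMAP) to the phosphonate ester F2. Ozonolysis of the electron-rich propenyl group (one equivalent of O3, then PPh3; the electron-poor methylene lactone reacts more slowly) gives the aldehyde F3. An intramolecular Horner–Wadsworth–Emmons reaction under Masamune–Roush conditions (LiCl, iPr2NEt, MeCN, high dilution) closes the ring to 26; the nine-membered ring should allow only the Z enoate.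

3. Step 12. The epoxy ester may migrate from O6 to the freed O8 or be lost during methanolysis. The fallback sets out from 15 and returns at 29, carrying a silyl ether at C6 and adding the epoxy ester last. Compound 15 is silylated (tBuMe2SiOTf, 2,6-lutidine) to the silyl ether F4. K2CO3 in MeOH gives the triol F5, MnO2 the hydroxy lactone F6, and methacryloyl chloride the methacrylate F7. Ring-closing metathesis gives the nine-membered lactone F8, and the enolate acylation and dehydration of step 16 the furanone silyl ether F9. HF·pyridine frees the C6 alcohol F10, which is esterified with 19 under Yamaguchi conditions to give 29.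

Further compounds
F1 | step 16 | open-chain 5-isopropenyl-3(2H)-furanone from 25 | C/C=C/[C@H](OC(=O)[C@]1(C)O[C@@H]1C)[C@@H]2C(=C)C(=O)O[C@H]2C[C@@]3(C)OC(C(C)=C)=CC3=O
F2 | step 15 | 2-(diethoxyphosphoryl)propanoate of 24 | C/C=C/[C@H](OC(=O)[C@]1(C)O[C@@H]1C)[C@@H]2C(=C)C(=O)O[C@H]2C[C@@](C)(OC(=O)C(C)P(=O)(OCC)OCC)C(C)=O
F3 | step 15 | C5 aldehyde of F2 | O=C[C@H](OC(=O)[C@]1(C)O[C@@H]1C)[C@@H]2C(=C)C(=O)O[C@H]2C[C@@](C)(OC(=O)C(C)P(=O)(OCC)OCC)C(C)=O
F4 | step 12 | 6-O-tert-butyldimethylsilyl ether of 15 | C/C=C/[C@H](O[Si](C)(C)C(C)(C)C)[C@H](C(=C)COC(C)=O)[C@@H](OC(C)=O)C[C@@](C)(O[Si](C)(C)C)C(C)=O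
F5 | step 12 | 6-O-silyl triol | C/C=C/[C@H](O[Si](C)(C)C(C)(C)C)[C@H](C(=C)CO)[C@@H](O)C[C@@](C)(O)C(C)=O
F6 | step 12 | 6-O-silyl hydroxy lactone | C/C=C/[C@H](O[Si](C)(C)C(C)(C)C)[C@@H]1C(=C)C(=O)O[C@H]1C[C@@](C)(O)C(C)=O
F7 | step 12 | 6-O-silyl methacrylate | C/C=C/[C@H](O[Si](C)(C)C(C)(C)C)[C@@H]1C(=C)C(=O)O[C@H]1C[C@@](C)(OC(=O)C(C)=C)C(C)=O
F8 | step 12 | 6-O-silyl nine-membered lactone | C=C1C(=O)O[C@H]2C[C@](C)(C(C)=O)OC(=O)/C(C)=C\[C@H](O[Si](C)(C)C(C)(C)C)[C@H]12
F9 | step 12 | 6-O-silyl furanone | C=C1C(=O)O[C@H]2C[C@@]3(C)OC(=CC3=O)/C(C)=C\[C@H](O[Si](C)(C)C(C)(C)C)[C@H]12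
F10 | step 12 | C6 alcohol of the furanone | C=C1C(=O)O[C@H]2C[C@@]3(C)OC(=CC3=O)/C(C)=C\[C@H](O)[C@H]12
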